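## Analysis of the target

The target 13 is an isoflavone: a 4H-chromen-4-one in which a benzo ring (ring A, C4a to C8a) is fused to a 4-pyranone (ring C, O1 to C4), with a 3,4,5-trimethoxyphenyl group (ring B) on C3. It has no stereocentre, so the problem is one of constitution. Ring A carries two neighbouring oxygens, a free hydroxyl on C6 and a methyl ether on C7, and these must be told apart beside three further aryl methyl ethers, which rules out any late demethylation. The sensitive parts are the pyranone ring, which hydroxide and amines open by attack at C2, and the oxygen-rich ring A, which is easily oxidised once its hydroxyls are free. The 7-oxygen is para to C4a and so conjugated with the C4 carbonyl, while the 6-oxygen is not; this difference in acidity is the only handle once both are free. The plan rests on one feature: the C4a–C8a bond is also the C5=C6 double bond of a monocyclic 3-aryl-4H-pyran-4-one, and C5 to C8 with the oxygens on C6 and C7 form a 2,3-dioxygenated buta-1,3-diene. Ring A can therefore be added last by a (4+2) union across the free enone double bond of a pyranone that already carries ring B, followed by loss of four hydrogens. The difficulty is that a plain 4-pyranone is a poor dienophile, and that the adduct holds its ring oxygen β to a ketone, so it can lose that oxygen by elimination instead of being dehydrogenated.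

## Retrosynthetic reasoning

**O7–CH3.** The methyl group on O7 of 13 is cut first, leading back to the diol 12. Cutting here lets both ring A oxygens come from one symmetrical building block. The forward reaction must alkylate only the 7-hydroxyl, which is the more acidic because its anion is a vinylogous carboxylate of the C4 carbonyl.

**O–Si bonds and four C–H bonds.** The diol 12 comes from its bis-silyl ether 11, and 11 from the tetrahydro compound 10 by removal of the hydrogens on C4a, C5, C8 and C8a. The silyl groups are kept until ring A is aromatic. Free, the enediol of 10 would be a 1,2-diketone with acidic hydrogens on C8, and the ring oxygen on C8a would be eliminated. The forward oxidation must abstract hydride faster than the C8a–O1 bond can ionise.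

**C4a–C5 and C8–C8a.** These two bonds of 10 are cut together, giving the pyranone 5 and the diene 7. This is the disconnection that forms ring A in one operation from a partner carrying ring B and ring C and a four-carbon partner carrying both oxygens. Because 7 is symmetrical there is no orientation question. Forward, 5 has to be made electrophilic enough: O-silylation to the pyrylium salt 8 should allow attack of 7 at C6, and the resulting ion 9 should close onto C5.

**C3–C1′ (ring C to ring B).** The pyranone 5 is cut at the biaryl-type bond into the bromopyranone 3 and the boronic acid 4. A cross-coupling on a zerovalent palladium catalyst is the most dependable way to join a vinylogous α-halo enone to an electron-rich arene. The bromide 3 goes back to the parent pyranone 1 by halogen addition to one enone double bond and loss of hydrogen halide from the dibromide 2.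

**O–Si bonds of the diene.** The diene 7 is the double enol silane of the diketone 6, reached in one step by silylating both carbonyl oxygens while removing a proton from each methyl group.

## Alternatives that were turned down

**Alternative 1:** Ring A arrives as an aryne, and the bonds made are O1–C8a and C4–C4a. The symmetrical aryne set free by fluoride from the silyl triflate A1 would insert into the acyl C–O bond of the arylacetic acid A2 and give the 2-hydroxyaryl benzyl ketone A3 without closing a ring. A one-carbon condensation then builds ring C, and debenzylation leads to the diol 12.
- For: every reaction type is established, the aryne is symmetrical, and the closure of a 2-hydroxydeoxybenzoin to an isoflavone is very dependable. On precedent this route is stronger than the chosen one.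
- Against: A1 needs four to five steps from a catechol. The acid may simply protonate the aryne-derived anion and stop at the aryl ester. Both ring A oxygens arrive as identical benzyl ethers, so the same selective 7-O-methylation of 12 remains. An unsymmetrical aryne would only replace that problem with an orientation problem in the insertion.
- Comparison: about nine steps against seven. The chosen route reaches 12 from cheaper components and adds ring A to a finished ring B–ring C unit, at the price of an unproven key step.

**Alternative 2:** Ring A is built from the tetronate A4. Its silyloxyfuran A5 would add across the alkynyl ketone A6, forming C5–C6 and C4a–C8a. Opening of the oxygen bridge and tautomerisation would give the 2,5-dihydroxy-4-methoxyphenyl ketone A7, and a one-carbon closure then gives 13 directly.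
- For: the methyl ether on C7 is present from the start and the C6 oxygen appears as a free hydroxyl, so no late differentiation is needed. The route is about five steps. On both points it is stronger than the chosen route.
- Against: A6 is a terminal ynone with acidic benzylic hydrogens between the arene and the carbonyl, prone to isomerisation and self-condensation. Silyloxyfurans tend to react with ynones by vinylogous conjugate addition and stop at open-chain butenolides. A7 is an electron-rich hydroquinone that oxidises readily.
- Comparison: the chosen route offers bench-stable partners, a cross-coupling that fixes ring B early, and an annulation that would carry over to other 3-aryl-pyranones. It pays with two more steps and the late methylation.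

**Alternative 3:** Ring C is closed through an aryne, forming O1–C8a. The enolate of the formyl ketone A8 would lose hydrogen bromide across C8–C8a under a strong amide base, the enolate oxygen would add to C8a, and protonation at C8 gives the protected isoflavone A9. Acetal cleavage then gives 13.
- For: O6 and O7 are differentiated from the start, only one aryne can form, the tether fixes where the oxygen adds, and no transition metal is needed. On regiochemical certainty in ring A it is stronger than the chosen route.
- Against: amide bases open chromones at C2 and add to arynes themselves, the stabilised enolate is a weak nucleophile, and A8 needs a long linear preparation plus a final deprotection (roughly eight to nine steps). The same bond could be made more gently by copper catalysis, so the aryne adds risk without benefit.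
- Comparison: the chosen route is shorter and milder, but its key step is unproven and it needs the late methylation.

Key step: step 4

Remark on the chemistry: the target is achiral; the two stereocentres formed in step 4 arise as a racemate and are removed in step 5, so no absolute control is planned. Me3SiOTf in step 4 is used in substoichiometric amount and is released again in each turnover.

## Route

Step 1
Reactants: 1 4H-pyran-4-one
Product: 3 3-bromo-4H-pyran-4-one, via trans-2,3-dibromo-2,3-dihydro-4H-pyran-4-one 2 (not isolated)
Conditions: Br2 (1.0 equiv), CH2Cl2, 0 °C; then Et3N (1.1 equiv), 0 °C → rt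
Reagents that add atoms: bromine, BrBr
Why: Electrophilic addition of bromine across one enol-ether double bond gives the trans dibromide 2, and E1cB dehydrobromination follows: Et3N removes the acidic H3 next to the carbonyl and bromide leaves from the acetal-like C2. One equivalent of bromine at 0 °C should leave the second double bond untouched.

Step 2
Reactants: 3 3-bromo-4H-pyran-4-one; 4 (3,4,5-trimethoxyphenyl)boronic acid
Product: 5 3-(3,4,5-trimethoxyphenyl)-4H-pyran-4-one
Conditions: Pd(PPh3)4 (5 mol %, zerovalent palladium), Na2CO3 (2 equiv), DME/H2O, 80 °C
Reagents that add atoms: none
Why: Suzuki–Miyaura coupling; the C3–Br bond of the vinylogous α-bromo enone undergoes oxidative addition readily and the electron-rich boronic acid transmetalates under mild carbonate conditions, which the pyranone ring should tolerate.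

Step 3
Reactants: 6 butane-2,3-dione
Product: 7 2,3-bis(trimethylsilyloxy)buta-1,3-diene
Conditions: Me3SiOTf (2.2 equiv), Et3N (2.5 equiv), Et2O, 0 °C → rt; pentane extraction, distillation
Reagents that add atoms: trimethylsilyl trifluoromethanesulfonate, C[Si](C)(C)OS(=O)(=O)C(F)(F)F
Why: Soft enolisation: each carbonyl oxygen is silylated and the adjacent methyl group is deprotonated by the amine, giving the double enol silane without the aldol self-condensation that stronger bases cause with this diketone.

Step 4
Reactants: 5 3-(3,4,5-trimethoxyphenyl)-4H-pyran-4-one; 7 2,3-bis(trimethylsilyloxy)buta-1,3-diene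
Product: 10 rac-(4aS,8aR)-3-(3,4,5-trimethoxyphenyl)-6,7-bis(trimethylsilyloxy)-4a,5,8,8a-tetrahydro-4H-chromen-4-one (cis ring fusion), via 4-silyloxypyrylium triflate 8 (not isolated), via open-chain oxocarbenium triflate 9 (not isolated)
Conditions: Me3SiOTf (20 mol %), 2,6-di-tert-butylpyridine (10 mol %), CH2Cl2, −78 → −20 °C, slow addition of 7 (1.3 equiv); pyridine, then cold aq NaHCO3
Reagents that add atoms: none
Why: Proposed new method: O-silylation of 5 by Me3SiOTf should give the aromatic 4-silyloxypyrylium ion 8, whose unhindered C6 is attacked by a methylene terminus of the bis(enol silane) 7 in a Mukaiyama–Michael addition, forming C8–C8a and leaving the oxocarbenium ion 9, an O-silylated 2-silyloxy enone whose positive charge is shared with the far methylene carbon. The 4-silyloxy-2H-pyran part of 9 is an enol silane nucleophilic at the former C5 of the pyranone, and it should collapse onto that methylene carbon to form C4a–C5, a 6-(enolexo)-endo-trig closure of the carbocycle that completes a stepwise (4+2) addition and passes the silyl cation on to the next molecule of 5. The closest known reactions are the silyl-triflate-promoted conjugate additions of enol silanes to 4-pyranones and chromones through silyloxypyrylium ions and the Diels–Alder reactions of 3-acyl- and 3-cyanochromones with siloxydienes; a bis(silyloxy)diene adding to a pyranone that lacks an activating group has no precedent. The C8a stereocentre arises without control in the first addition, and C4a is then fixed relative to it because the four-carbon chain on C8a can reach the neighbouring enol carbon only from its own face, so the ring fusion must be cis and the adduct racemic. The step needs site selectivity between the two enone double bonds and a clean mono-annulation: the 3-aryl group shields C2 and would force a quaternary centre in the second bond formation, so reaction at C5=C6 is expected, the symmetrical diene removes any question of orientation, and slow addition of 7 at low temperature should keep intermolecular capture of 9 behind ring closure. The hindered pyridine scavenges triflic acid, which would otherwise strip the silyl groups from 7, and the quench is kept weakly basic and cold so that the ring oxygen on C8a is not eliminated from C4a.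

Step 5
Reactants: 10 rac-(4aS,8aR)-3-(3,4,5-trimethoxyphenyl)-6,7-bis(trimethylsilyloxy)-4a,5,8,8a-tetrahydro-4H-chromen-4-one
Product: 11 3-(3,4,5-trimethoxyphenyl)-6,7-bis(trimethylsilyloxy)-4H-chromen-4-one
Conditions: DDQ (2.2 equiv), 2,4,6-collidine (0.5 equiv), PhMe, 0 °C → rt, crude 10 added slowly to the oxidant; filtration, crude carried on
Reagents that add atoms: none
Why: DDQ dehydrogenation by two rounds of hydride abstraction and proton loss: the electron-rich enediol disilyl ether gives up an allylic hydride from C5 or C8 to form a 1,3-diene, and the second equivalent removes the C8a hydride, now allylic and next to oxygen, so that loss of H4a aromatises ring A and restores the pyranone double bond. Keeping the oxidant in excess and the silyl groups in place should let oxidation outrun ionisation of the C8a–O1 bond; both stereocentres disappear here.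

Step 6
Reactants: 11 3-(3,4,5-trimethoxyphenyl)-6,7-bis(trimethylsilyloxy)-4H-chromen-4-one
Product: 12 6,7-dihydroxy-3-(3,4,5-trimethoxyphenyl)-4H-chromen-4-one
Conditions: KHF2 (2.5 equiv), MeOH, rt
Reagents that add atoms: none
Why: Fluoride cleavage of aryl silyl ethers, driven by the Si–F bond; the weakly acidic hydrogendifluoride avoids a catecholate, which would be prone to air oxidation, and leaves the pyranone ring and the methyl ethers alone.

Step 7
Reactants: 12 6,7-dihydroxy-3-(3,4,5-trimethoxyphenyl)-4H-chromen-4-one
Product: 13 6-hydroxy-7-methoxy-3-(3,4,5-trimethoxyphenyl)-4H-chromen-4-one (the target)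
Conditions: MeI (1.05 equiv), KHCO3 (1.05 equiv), DMF, rt → 40 °C
Reagents that add atoms: iodomethane, CI
Why: Williamson ether synthesis on the mono-phenoxide: the 7-hydroxyl, para to C4a and conjugated with the C4 carbonyl, is much the more acidic and is the only one that hydrogencarbonate ionises to a useful extent, so one methyl group should go onto O7. The 6-hydroxyl of the product is too weakly acidic for this base, which should stop the reaction after one alkylation.

## Compound list

1 | 4H-pyran-4-one | O=c1ccocc1 | starting material
2 | rac-(2S,3R)-2,3-dibromo-2,3-dihydro-4H-pyran-4-one (trans) | O=C1C=CO[C@@H](Br)[C@@H]1Br | intermediate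
3 | 3-bromo-4H-pyran-4-one | O=c1ccocc1Br | intermediate
4 | (3,4,5-trimethoxyphenyl)boronic acid | COc1cc(B(O)O)cc(OC)c1OC | starting material
5 | 3-(3,4,5-trimethoxyphenyl)-4H-pyran-4-one | COc1cc(cc(OC)c1OC)-c1coccc1=O | intermediate
6 | butane-2,3-dione | CC(=O)C(C)=O | starting material
7 | 2,3-bis(trimethylsilyloxy)buta-1,3-diene | C=C(O[Si](C)(C)C)C(=C)O[Si](C)(C)C | intermediate
8 | 3-(3,4,5-trimethoxyphenyl)-4-(trimethylsilyloxy)pyrylium trifluoromethanesulfonate | COc1cc(cc(OC)c1OC)-c1c[o+]ccc1O[Si](C)(C)C.[O-]S(=O)(=O)C(F)(F)F | intermediate
9 | rac-{1-[(2R)-5-(3,4,5-trimethoxyphenyl)-4-(trimethylsilyloxy)-2H-pyran-2-yl]-3-(trimethylsilyloxy)but-3-en-2-ylidene}(trimethylsilyl)oxonium trifluoromethanesulfonate | C=C(O[Si](C)(C)C)C(=[O+][Si](C)(C)C)C[C@H]1OC=C(c2cc(OC)c(OC)c(OC)c2)C(O[Si](C)(C)C)=C1.[O-]S(=O)(=O)C(F)(F)F | intermediate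
10 | rac-(4aS,8aR)-3-(3,4,5-trimethoxyphenyl)-6,7-bis(trimethylsilyloxy)-4a,5,8,8a-tetrahydro-4H-chromen-4-one (cis-fused, one enantiomer drawn) | O=C1C(=CO[C@@H]2CC(O[Si](C)(C)C)=C(O[Si](C)(C)C)C[C@H]12)c1cc(OC)c(OC)c(OC)c1 | intermediate
11 | 3-(3,4,5-trimethoxyphenyl)-6,7-bis(trimethylsilyloxy)-4H-chromen-4-one | COc1cc(cc(OC)c1OC)-c1coc2cc(O[Si](C)(C)C)c(O[Si](C)(C)C)cc2c1=O | intermediate
12 | 6,7-dihydroxy-3-(3,4,5-trimethoxyphenyl)-4H-chromen-4-one | COc1cc(cc(OC)c1OC)-c1coc2cc(O)c(O)cc2c1=O | intermediate
13 | 6-hydroxy-7-methoxy-3-(3,4,5-trimethoxyphenyl)-4H-chromen-4-one | COc1cc2occ(-c3cc(OC)c(OC)c(OC)c3)c(=O)c2cc1O | target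

## Step count and least certain steps

Total: 7 steps. Longest linear sequence: 6 steps (steps 1, 2, 4, 5, 6, 7); step 3 is a one-step side branch.

**Step 4 (key step, the proposed new method).**
- What may go wrong: the annulation may stall or never start. The pyrylium ion 8 may be too weakly electrophilic for a 2-silyloxy alkene. Traces of triflic acid may protodesilylate 7 faster than it adds. The open-chain ion 9 may be captured by a second molecule of 7 (oligomerisation) or lose its silyl group and stop after the first bond. The adduct may undergo β-elimination of its ring oxygen during the quench.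
- Fallback (known chemistry, abandons the cycloaddition): it sets out from the boronic acid 4 and comes back at the target 13. Purchased 2-methoxybenzene-1,4-diol F1 is acylated para to its methoxy group (AcOH, BF3·OEt2, Friedel–Crafts) to 1-(2,5-dihydroxy-4-methoxyphenyl)ethan-1-one F2. The non-chelated 5-hydroxyl is benzylated (BnBr, K2CO3, acetone) to 1-[5-(benzyloxy)-2-hydroxy-4-methoxyphenyl]ethan-1-one F3. Condensation with N,N-dimethylformamide dimethyl acetal gives (E)-1-[5-(benzyloxy)-2-hydroxy-4-methoxyphenyl]-3-(dimethylamino)prop-2-en-1-one F4. Iodine cyclises and iodinates it to 6-(benzyloxy)-3-iodo-7-methoxy-4H-chromen-4-one F5. Suzuki–Miyaura coupling with 4 [Pd(PPh3)4, zerovalent palladium, Na2CO3, DME/H2O] gives 6-(benzyloxy)-7-methoxy-3-(3,4,5-trimethoxyphenyl)-4H-chromen-4-one F6, and hydrogenolysis (H2, Pd/C) gives 13. This path also has O6 and O7 differentiated from the start.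

**Step 5.**
- What may go wrong: aromatisation by elimination instead of dehydrogenation. After the first hydride abstraction the C8a–O1 bond is allylic and its oxygen is a vinylogous carboxylate leaving group, so acid from the spent quinone can ionise it. Base can trigger E1cB opening from C4a. Both paths end in ring opening. Early loss of the silyl groups would expose a 1,2-diketone that eliminates still more readily, and a freed catechol could be over-oxidised.
- Fallback: it sets out from 10 and comes back at 11. Soft enolisation of the C4 ketone (Me3SiOTf, Et3N, CH2Cl2, −78 °C) gives rac-(8aR)-3-(3,4,5-trimethoxyphenyl)-4,6,7-tris(trimethylsilyloxy)-5,8-dihydro-8aH-chromene F7, a 2H-pyran with no hydrogen left on C4a. Hydride abstraction from C8a (DDQ or Ph3C+ BF4−) then leads directly to the pyrylium stage, the classical 2H-pyran-to-pyrylium oxidation, at which the ring oxygen can no longer leave. A second equivalent of oxidant aromatises the remaining cyclohexadiene ring, and loss of the O4 silyl group on work-up returns 11.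

**Step 7.**
- What may go wrong: incomplete site selectivity and over-alkylation. The mono-anion is a hydrogen-bonded pair in which the less populated 6-phenoxide is the stronger nucleophile, and any excess base exposes the second hydroxyl.
- Fallback: it sets out from 12 and comes back at 13. Mitsunobu etherification with methanol (PPh3, diisopropyl azodicarboxylate, THF, 0 °C) activates the alcohol under neutral conditions, and the phenol enters only after protonating the betaine, which favours the more acidic 7-hydroxyl and never forms a dianion. No new compound arises (entry F0).

## Further compounds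

F1 | step 4 | 2-methoxybenzene-1,4-diol | COc1cc(O)ccc1O
F2 | step 4 | 1-(2,5-dihydroxy-4-methoxyphenyl)ethan-1-one | CC(=O)c1cc(O)c(OC)cc1O
F3 | step 4 | 1-[5-(benzyloxy)-2-hydroxy-4-methoxyphenyl]ethan-1-one | CC(=O)c1cc(OCc2ccccc2)c(OC)cc1O
F4 | step 4 | (E)-1-[5-(benzyloxy)-2-hydroxy-4-methoxyphenyl]-3-(dimethylamino)prop-2-en-1-one | CN(C)/C=C/C(=O)c1cc(OCc2ccccc2)c(OC)cc1O
F5 | step 4 | 6-(benzyloxy)-3-iodo-7-methoxy-4H-chromen-4-one | COc1cc2occ(I)c(=O)c2cc1OCc1ccccc1
F6 | step 4 | 6-(benzyloxy)-7-methoxy-3-(3,4,5-trimethoxyphenyl)-4H-chromen-4-one | COc1cc2occ(-c3cc(OC)c(OC)c(OC)c3)c(=O)c2cc1OCc1ccccc1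
F7 | step 5 | rac-(8aR)-3-(3,4,5-trimethoxyphenyl)-4,6,7-tris(trimethylsilyloxy)-5,8-dihydro-8aH-chromene | COc1cc(cc(OC)c1OC)C1=CO[C@@H]2CC(O[Si](C)(C)C)=C(O[Si](C)(C)C)CC2=C1O[Si](C)(C)C
F0 | step 7 | none | none
A1 | alternative 1 | 4,5-bis(benzyloxy)-2-(trimethylsilyl)phenyl trifluoromethanesulfonate | C[Si](C)(C)c1cc(OCc2ccccc2)c(OCc2ccccc2)cc1OS(=O)(=O)C(F)(F)F
A2 | alternative 1 | (3,4,5-trimethoxyphenyl)acetic acid | COc1cc(CC(=O)O)cc(OC)c1OC
A3 | alternative 1 | 1-[4,5-bis(benzyloxy)-2-hydroxyphenyl]-2-(3,4,5-trimethoxyphenyl)ethan-1-one | COc1cc(CC(=O)c2cc(OCc3ccccc3)c(OCc3ccccc3)cc2O)cc(OC)c1OC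
A4 | alternative 2 | 4-methoxyfuran-2(5H)-one (methyl tetronate) | COC1=CC(=O)OC1
A5 | alternative 2 | 4-methoxy-2-(trimethylsilyloxy)furan | COc1coc(O[Si](C)(C)C)c1
A6 | alternative 2 | 1-(3,4,5-trimethoxyphenyl)but-3-yn-2-one | COc1cc(CC(=O)C#C)cc(OC)c1OC
A7 | alternative 2 | 1-(2,5-dihydroxy-4-methoxyphenyl)-2-(3,4,5-trimethoxyphenyl)ethan-1-one | COc1cc(O)c(cc1O)C(=O)Cc1cc(OC)c(OC)c(OC)c1
A8 | alternative 3 | 3-[2-bromo-4-methoxy-5-(methoxymethoxy)phenyl]-3-oxo-2-(3,4,5-trimethoxyphenyl)propanal | COCOc1cc(C(=O)C(C=O)c2cc(OC)c(OC)c(OC)c2)c(Br)cc1OC
A9 | alternative 3 | 7-methoxy-6-(methoxymethoxy)-3-(3,4,5-trimethoxyphenyl)-4H-chromen-4-one | COCOc1cc2c(cc1OC)occ(-c1cc(OC)c(OC)c(OC)c1)c2=O
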